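The side chain is disconnected between its allylic CH2 and the alkene CH, so that the ring-bound CH(CH3)CH2 unit becomes an isopropenyl group on C8 (the side-chain-bearing carbon of the cyclopropane-fused cyclooctene–butenolide core). In one flask, 9-BBN hydroboration of this 1,1-disubstituted alkene sets the side-chain methyl stereocentre under control of C8 and the cis acetoxy group on C1, and B-alkyl Suzuki–Miyaura coupling with an (E)-vinyl iodide forms the CH2–CH bond and brings in the tertiary allylic hydroperoxide as a peroxyketal. The core is built by two-carbon enamine–propiolate ring expansion of an enantiopure cyclopropyl cyclohexanone and exo-face functionalisation of the resulting tub-shaped eight-membered ring.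

Key step: step 15

Remark on numbering: the eight-membered ring is numbered C1 (acetoxy carbon), C2 (CH2), C3 (CH–CH3), C4 and C5 (cyclopropane CH; C9 is the cyclopropane CH2), C6 (butenolide carbon bearing the lactone C=O), C7 (butenolide carbon bearing OCH2) and C8 (side-chain carbon). In the target the C1 oxygen, the C8 substituent and C9 lie on one ring face, and the C3 methyl on the other.

Assumption: β-keto ester 10 reacts through its conjugated dienol tautomer, whose ring should be a tub with C9 and the C3 methyl both exo; reagents are expected to attack the C8=C1 alkene from its exo face, which is the face of C9.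

Step 1
Reactants: 1 propanal; 2 but-3-en-2-one
Product: 3 (R)-2-methyl-5-oxohexanal
Conditions: (S)-2-[methoxy(diphenyl)methyl]pyrrolidine (5 mol %), ethyl 3,4-dihydroxybenzoate (20 mol %), neat, 4 °C
Reagents that add atoms: none
Why: Organocatalytic enamine Michael addition, in which the diphenylmethyl ether group of the (S)-catalyst shields one face of the E-enamine of propanal so that the enone should add to the other face and give the (R)-α-methyl aldehyde.

Step 2
Reactants: 3 (R)-2-methyl-5-oxohexanal
Product: 4 (R)-4-methylcyclohex-2-en-1-one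
Conditions: LiOH, i-PrOH, rt
Reagents that add atoms: none
Why: Intramolecular aldol condensation of the methyl ketone onto the aldehyde (Robinson-type closure), expected to be faster than epimerisation of the aldehyde α-centre, which becomes the non-enolisable C4 of the enone.

Step 3
Reactants: 4 (R)-4-methylcyclohex-2-en-1-one
Product: 5 (1S,5R,6S)-5-methylbicyclo[4.1.0]heptan-2-one
Conditions: Me3S(O)I, NaH, DMSO, rt
Reagents that add atoms: trimethylsulfoxonium iodide C[S+](C)(C)=O.[I-]
Why: Corey–Chaykovsky cyclopropanation, in which the sulfoxonium ylide should add to the enone β-carbon anti to the adjacent methyl group and close to the cis-fused cyclopropyl ketone with CH2 trans to methyl (C3, C4, C5 of the target).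

Step 4
Reactants: 5 (1S,5R,6S)-5-methylbicyclo[4.1.0]heptan-2-one
Product: 6 1-[(1S,5R,6S)-5-methylbicyclo[4.1.0]hept-2-en-2-yl]pyrrolidine
Conditions: pyrrolidine, TsOH (cat.), PhH, reflux (Dean–Stark)
Reagents that add atoms: pyrrolidine C1CCNC1
Why: Enamine formation, which can only take place toward the CH2 α-carbon because the other α-carbon is a cyclopropane CH.

Step 5
Reactants: 6 1-[(1S,5R,6S)-5-methylbicyclo[4.1.0]hept-2-en-2-yl]pyrrolidine; 7 methyl propiolate
Product: 10 methyl (1S,7R,8S)-7-methyl-2-oxobicyclo[6.1.0]non-4-ene-3-carboxylate, via aminocyclobutene adduct 8 (not isolated), via dienamine ester 9 (not isolated)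
Conditions: Et2O, 0 °C → reflux; then 1 M aq. HCl, THF, rt
Reagents that add atoms: water O
Why: Two-carbon ring expansion of a cyclic enamine with an acetylenic ester: [2+2] cycloaddition (enamine β-carbon to the alkyne CH terminus), ring opening of the push–pull cyclobutene to the cis,cis-cyclooctadiene and hydrolysis should give the eight-membered β-keto ester with C6 as ketone, the ester on C7 and a C8=C1 alkene, the three stereocentres being untouched.

Step 6
Reactants: 10 methyl (1S,7R,8S)-7-methyl-2-oxobicyclo[6.1.0]non-4-ene-3-carboxylate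
Product: 12 methyl (1S,5R,7R,8S)-5-hydroxy-7-methyl-2-oxobicyclo[6.1.0]non-3-ene-3-carboxylate, via epoxy keto ester 11 (not isolated)
Conditions: mCPBA, CH2Cl2, 0 °C
Reagents that add atoms: 3-chloroperoxybenzoic acid OOC(=O)c1cccc(Cl)c1
Why: Vinylogous (γ) hydroxylation of a dienol by epoxidation of its γ,δ-alkene and enol-driven opening of the epoxide; attack on the exo face of C8=C1 in the tub-shaped dienol should place the C1 oxygen cis to the cyclopropane CH2.

Step 7
Reactants: 12 methyl (1S,5R,7R,8S)-5-hydroxy-7-methyl-2-oxobicyclo[6.1.0]non-3-ene-3-carboxylate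
Product: 13 methyl (1S,4R,5R,7R,8S)-5-hydroxy-7-methyl-2-oxo-4-(prop-1-en-2-yl)bicyclo[6.1.0]nonane-3-carboxylate
Conditions: isopropenylmagnesium bromide (3 equiv), THF, −78 → −20 °C; aq. NH4Cl
Reagents that add atoms: isopropenylmagnesium bromide CC(=C)[Mg]Br
Why: Alkoxide-directed (ligand-assisted) conjugate addition of a Grignard reagent to a cyclic γ-hydroxy enone, in which the C1 magnesium alkoxide should deliver the alkenyl group to C8 of the doubly activated alkylidene β-keto ester on its own face, setting C8 cis to the C1 oxygen.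

Step 8
Reactants: 13 methyl (1S,4R,5R,7R,8S)-5-hydroxy-7-methyl-2-oxo-4-(prop-1-en-2-yl)bicyclo[6.1.0]nonane-3-carboxylate
Product: 14 methyl (1S,4S,5R,7R,8S)-5-hydroxy-7-methyl-4-(prop-1-en-2-yl)-2-(trifluoromethylsulfonyloxy)bicyclo[6.1.0]non-2-ene-3-carboxylate
Conditions: NaH (1.05 equiv), THF, 0 °C; PhNTf2, 0 °C → rt
Reagents that add atoms: N-phenylbis(trifluoromethanesulfonimide) O=S(=O)(N(c1ccccc1)S(=O)(=O)C(F)(F)F)C(F)(F)F
Why: O-triflation of the β-keto ester enolate, which should form selectively because the β-keto ester is far more acidic than the secondary alcohol and the other α-carbon is a cyclopropane CH.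

Step 9
Reactants: 14 methyl (1S,4S,5R,7R,8S)-5-hydroxy-7-methyl-4-(prop-1-en-2-yl)-2-(trifluoromethylsulfonyloxy)bicyclo[6.1.0]non-2-ene-3-carboxylate
Product: 15 (1S,4S,5R,7R,8S)-5-hydroxy-3-(hydroxymethyl)-7-methyl-4-(prop-1-en-2-yl)bicyclo[6.1.0]non-2-en-2-yl trifluoromethanesulfonate
Conditions: DIBAL-H (4 equiv), CH2Cl2, −78 → −20 °C; aq. Rochelle salt
Reagents that add atoms: none
Why: 1,2-Reduction of the β-triflyloxy enoate to the allylic alcohol should leave the vinyl triflate intact, and any lactone formed between the C1 hydroxyl and the ester of 14 would be reduced to the same diol.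

Step 10
Reactants: 15 (1S,4S,5R,7R,8S)-5-hydroxy-3-(hydroxymethyl)-7-methyl-4-(prop-1-en-2-yl)bicyclo[6.1.0]non-2-en-2-yl trifluoromethanesulfonate
Product: 16 tricyclic hydroxy butenolide (the target core with free C1–OH and isopropenyl on C8)
Conditions: Pd(PPh3)4 (10 mol %), CO (1 atm), Et3N, MeCN, 60 °C
Reagents that add atoms: carbon monoxide [C-]#[O+]
Why: Palladium-catalysed carbonylative lactonisation of a (Z)-3-(triflyloxy)allylic alcohol, in which oxidative addition, CO insertion and capture of the acyl palladium by the primary allylic hydroxyl should close the five-membered butenolide faster than the distant C1 hydroxyl can react.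

Step 11
Reactants: 16 tricyclic hydroxy butenolide
Product: 17 tricyclic acetoxy butenolide (the target with an isopropenyl group on C8 in place of the side chain)
Conditions: Ac2O, pyridine, DMAP (cat.), CH2Cl2, rt
Reagents that add atoms: acetic anhydride CC(=O)OC(C)=O
Why: Standard acylation of the only hydroxyl group, with retention at C1.

Step 12
Reactants: 18 2-methylbut-3-yn-2-ol
Product: 20 (E)-4-iodo-2-methylbut-3-en-2-ol, via vinylstannane 19 (not isolated)
Conditions: Bu3SnH, AIBN (cat.), PhMe, 80 °C; then I2, CH2Cl2, 0 °C
Reagents that add atoms: iodine II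
Why: Radical hydrostannation of the terminal alkyne should give the thermodynamic (E)-β-stannane, and iododestannylation proceeds with retention of alkene geometry.

Step 13
Reactants: 20 (E)-4-iodo-2-methylbut-3-en-2-ol
Product: 21 (E)-3-hydroperoxy-1-iodo-3-methylbut-1-ene
Conditions: 50% aq. H2O2, H2SO4 (cat.), Et2O, 0 °C → rt
Reagents that add atoms: hydrogen peroxide OO
Why: Acid-catalysed perhydrolysis (SN1) of a tertiary allylic alcohol, in which the allyl cation should be captured at its tertiary terminus so that the (E)-vinyl iodide is kept.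

Step 14
Reactants: 21 (E)-3-hydroperoxy-1-iodo-3-methylbut-1-ene
Product: 22 (E)-1-iodo-3-[(2-methoxypropan-2-yl)peroxy]-3-methylbut-1-ene
Conditions: 2-methoxypropene, PPTS (cat.), CH2Cl2, 0 °C
Reagents that add atoms: 2-methoxypropene COC(C)=C
Why: Acid-catalysed addition of the hydroperoxide to the enol ether should give the base-stable monoperoxyketal, a dialkyl-type peroxide suited to palladium coupling.

Step 15
Reactants: 17 tricyclic acetoxy butenolide; 22 (E)-1-iodo-3-[(2-methoxypropan-2-yl)peroxy]-3-methylbut-1-ene
Product: 24 peroxyketal of the target (the target with its OOH capped as the 2-methoxypropan-2-yl peroxyketal), via alkylborane 23 (not isolated)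
Conditions: 9-BBN (1.5 equiv), THF, 0 °C → rt; then 3 M aq. K3PO4, 22, PdCl2(dppf) (10 mol %), AsPh3 (10 mol %), DMF, rt
Reagents that add atoms: none
Why: 9-BBN adds across the isopropenyl group in a four-centre, syn, anti-Markovnikov fashion (boron to the CH2 terminus, hydrogen to the carbon on C8), and after base activation of the borane, oxidative addition of Pd(0) into the C–I bond of 22, transmetalation of the primary alkyl group and reductive elimination form the CH2–CH(sp2) bond. The closest known reaction type is the one-pot hydroboration/B-alkyl Suzuki–Miyaura coupling of a 1,1-disubstituted alkene with an (E)-vinyl iodide; no ring is closed. The methyl-bearing stereocentre is set in the hydroboration by 1,2-induction from C8: in the rotamer with C8–H eclipsing C=CH2 the cis acetoxy group on C1 screens the C1-side face, so the bulky borane should deliver hydrogen from the face next to the planar butenolide carbon C7, which gives the required R configuration. The step needs chemoselectivity for the isopropenyl group over the tetrasubstituted electron-poor butenolide alkene and the ester carbonyls (9-BBN reduces these only slowly), retention of the E geometry (stereospecific oxidative addition and reductive elimination) and survival of the O–O bond (peroxyketal; excess B–H is destroyed by the aqueous base before 22 and palladium are added).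

Step 16
Reactants: 24 peroxyketal of the target
Product: 25 target hydroperoxide
Conditions: AcOH/THF/H2O (4:2:1), rt
Reagents that add atoms: none
Why: Mild acid hydrolysis of the 2-methoxyprop-2-yl peroxyketal should release the hydroperoxide and leave the acetate, the butenolide and the E alkene unchanged.

Compound list
1 | propanal | CCC=O | starting material
2 | but-3-en-2-one (methyl vinyl ketone) | CC(=O)C=C | starting material
3 | (R)-2-methyl-5-oxohexanal | C[C@@H](C=O)CCC(C)=O | intermediate
4 | (R)-4-methylcyclohex-2-en-1-one | C[C@@H]1CCC(=O)C=C1 | intermediate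
5 | (1S,5R,6S)-5-methylbicyclo[4.1.0]heptan-2-one (cyclopropane CH2 trans to methyl) | C[C@@H]1CCC(=O)[C@H]2C[C@@H]12 | intermediate
6 | 1-[(1S,5R,6S)-5-methylbicyclo[4.1.0]hept-2-en-2-yl]pyrrolidine | C[C@@H]1CC=C(N2CCCC2)[C@H]3C[C@@H]13 | intermediate
7 | methyl propiolate | C#CC(=O)OC | starting material
8 | cis-fused aminocyclobutene [2+2] adduct of 6 and 7 (configuration of the two new ring-fusion carbons not defined) | C[C@@H]1CC2C=C(C(=O)OC)C2(N3CCCC3)[C@H]4C[C@@H]14 | intermediate (not isolated)
9 | methyl (1S,7R,8S)-7-methyl-2-(pyrrolidin-1-yl)bicyclo[6.1.0]nona-2,4-diene-3-carboxylate (both ring alkenes cis) | C[C@@H]1C/C=C\C(C(=O)OC)=C(N2CCCC2)/[C@H]3C[C@@H]13 | intermediate (not isolated)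
10 | methyl (1S,7R,8S)-7-methyl-2-oxobicyclo[6.1.0]non-4-ene-3-carboxylate (cis ring alkene; C3 epimers in equilibrium with the conjugated dienol) | C[C@@H]1C/C=C\C(C(=O)OC)C(=O)[C@H]2C[C@@H]12 | intermediate
11 | 4,5-epoxide of 10 (oxirane oxygen cis to the cyclopropane CH2) | C[C@@H]1C[C@H]2O[C@H]2C(C(=O)OC)C(=O)[C@H]3C[C@@H]13 | intermediate (not isolated)
12 | methyl (1S,5R,7R,8S)-5-hydroxy-7-methyl-2-oxobicyclo[6.1.0]non-3-ene-3-carboxylate (OH cis to the cyclopropane CH2) | C[C@@H]1C[C@@H](O)/C=C(C(=O)OC)\C(=O)[C@H]2C[C@@H]12 | intermediate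
13 | methyl (1S,4R,5R,7R,8S)-5-hydroxy-7-methyl-2-oxo-4-(prop-1-en-2-yl)bicyclo[6.1.0]nonane-3-carboxylate (C3 epimers and enol) | C[C@@H]1C[C@@H](O)[C@@H](C(C)=C)C(C(=O)OC)C(=O)[C@H]2C[C@@H]12 | intermediate
14 | methyl (1S,4S,5R,7R,8S)-5-hydroxy-7-methyl-4-(prop-1-en-2-yl)-2-(trifluoromethylsulfonyloxy)bicyclo[6.1.0]non-2-ene-3-carboxylate | C[C@@H]1C[C@@H](O)[C@@H](C(C)=C)/C(C(=O)OC)=C(OS(=O)(=O)C(F)(F)F)\[C@H]2C[C@@H]12 | intermediate
15 | (1S,4S,5R,7R,8S)-5-hydroxy-3-(hydroxymethyl)-7-methyl-4-(prop-1-en-2-yl)bicyclo[6.1.0]non-2-en-2-yl trifluoromethanesulfonate | C[C@@H]1C[C@@H](O)[C@@H](C(C)=C)/C(CO)=C(OS(=O)(=O)C(F)(F)F)\[C@H]2C[C@@H]12 | intermediate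
16 | tricyclic hydroxy butenolide: target ring system with C1–OH and C8–isopropenyl, both cis to the cyclopropane CH2, C3–CH3 trans | O[C@@H]1C[C@@H](C)[C@@H]2C[C@@H]2C2=C(COC2=O)[C@@H]1C(C)=C | intermediate
17 | tricyclic acetoxy butenolide: C1 acetate of 16 | CC(=O)O[C@@H]1C[C@@H](C)[C@@H]2C[C@@H]2C2=C(COC2=O)[C@@H]1C(C)=C | intermediate
18 | 2-methylbut-3-yn-2-ol | CC(C)(O)C#C | starting material
19 | (E)-2-methyl-4-(tributylstannyl)but-3-en-2-ol | CC(C)(O)/C=C/[Sn](CCCC)(CCCC)CCCC | intermediate (not isolated)
20 | (E)-4-iodo-2-methylbut-3-en-2-ol | CC(C)(O)/C=C/I | intermediate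
21 | (E)-3-hydroperoxy-1-iodo-3-methylbut-1-ene | CC(C)(OO)/C=C/I | intermediate
22 | (E)-1-iodo-3-[(2-methoxypropan-2-yl)peroxy]-3-methylbut-1-ene | COC(C)(C)OOC(C)(C)/C=C/I | intermediate
23 | B-alkyl-9-BBN adduct of 17 (boron on the side-chain CH2, methyl carbon configured as in the target) | CC(=O)O[C@@H]1C[C@@H](C)[C@@H]2C[C@@H]2C2=C(COC2=O)[C@@H]1[C@H](C)CB1C2CCCC1CCC2 | intermediate (not isolated)
24 | peroxyketal of the target (OO–C(CH3)2OCH3 in place of OOH) | CC(=O)O[C@@H]1C[C@@H](C)[C@@H]2C[C@@H]2C2=C(COC2=O)[C@@H]1[C@H](C)C/C=C/C(C)(C)OOC(C)(C)OC | intermediate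
25 | target hydroperoxide | CC(=O)O[C@@H]1C[C@@H](C)[C@@H]2C[C@@H]2C2=C(COC2=O)[C@@H]1[C@H](C)C/C=C/C(C)(C)OO | target

Total step count: 16. Longest linear sequence: 13 steps (steps 1–11, 15, 16); steps 12–14 make the vinyl iodide.

Steps most likely to fail

Step 15. The hydroboration may proceed with poor or reversed facial selectivity at the isopropenyl group, or the O–O bond may be reduced by boron hydride or palladium species during the one-pot coupling. The fallback sets out from 17 and separates the two events. Hydroboration with 9-BBN (or, if the intrinsic facial sense is the wrong one, rhodium-catalysed hydroboration with catecholborane, which is known to give the complementary sense with alkenes of this kind) and oxidation with NaBO3·4H2O would give the primary alcohol F1, at which stage the epimers at the methyl carbon can be separated. Appel iodination (I2, PPh3, imidazole) would give the primary iodide F2, and zinc insertion (Zn, LiCl, THF) the alkylzinc iodide F3. F3 would be joined to 22 by Negishi coupling (Pd2(dba)3, SPhos, THF, rt), which comes back to the route at 24.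

Step 7. Alkoxide direction may be lost, so that the Grignard reagent attacks anti to the C1 oxygen or adds 1,2 to the ketone. The fallback sets out from 12: silylation (TBSCl, imidazole, DMF) would give the silyl ether F4, and a catalyst-controlled rhodium(I)/chiral diene conjugate addition of potassium isopropenyltrifluoroborate (Hayashi–Miyaura type, ligand enantiomer matched to the exo face) would give the silyl ether F5. HF·pyridine would then remove the silyl group and return to 13.

Step 6. The epoxidation may show poor facial selectivity, the enol may be hydroxylated at C7 instead, or 10 may drift into its conjugated alkylidene tautomer before it is oxidised. The fallback sets out from 10: TBSOTf and Et3N would convert either tautomer into the silyl dienol ether F6, and a catalyst-controlled Jacobsen–Katsuki epoxidation ((salen)Mn(III)Cl, NaOCl) of the cis-disubstituted conjugated C8=C1 alkene would give the epoxy silyl enol ether F7. Fluoride (TBAF buffered with AcOH) would unmask the enolate, which opens the epoxide and returns to 12.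

Further compounds
F1 | step 15 | primary alcohol from hydroboration–oxidation of 17 (side-chain CH(CH3)CH2OH, methyl carbon as in the target) | CC(=O)O[C@@H]1C[C@@H](C)[C@@H]2C[C@@H]2C2=C(COC2=O)[C@@H]1[C@H](C)CO
F2 | step 15 | primary iodide from F1 | CC(=O)O[C@@H]1C[C@@H](C)[C@@H]2C[C@@H]2C2=C(COC2=O)[C@@H]1[C@H](C)CI
F3 | step 15 | alkylzinc iodide from F2 | CC(=O)O[C@@H]1C[C@@H](C)[C@@H]2C[C@@H]2C2=C(COC2=O)[C@@H]1[C@H](C)C[Zn]I
F4 | step 7 | tert-butyldimethylsilyl ether of 12 | C[C@@H]1C[C@@H](O[Si](C)(C)C(C)(C)C)/C=C(C(=O)OC)\C(=O)[C@H]2C[C@@H]12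
F5 | step 7 | tert-butyldimethylsilyl ether of 13 | C[C@@H]1C[C@@H](O[Si](C)(C)C(C)(C)C)[C@@H](C(C)=C)C(C(=O)OC)C(=O)[C@H]2C[C@@H]12
F6 | step 6 | tert-butyldimethylsilyl dienol ether of 10 | C[C@@H]1C/C=C\C(C(=O)OC)=C(O[Si](C)(C)C(C)(C)C)/[C@H]2C[C@@H]12
F7 | step 6 | C8–C1 epoxide of F6 (oxirane oxygen cis to the cyclopropane CH2) | C[C@@H]1C[C@H]2O[C@H]2/C(C(=O)OC)=C(O[Si](C)(C)C(C)(C)C)\[C@H]3C[C@@H]13
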